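A direct plan would take ring A from a bromophenol and build ring B last, by a Diels–Alder reaction of the 2-prenyl Chan-type diene A1 with the ring A ynone A2, followed by acid aromatisation to the resorcinol ketone A3.
Desilylation to the benzoin A4, oxidation to the dione and removal of the MOM group would end a sequence of about twelve steps.
Its first weak step would be the cycloaddition that closes ring B: only frontier-orbital bias would choose between the wanted regiochemistry, a Michael or [3+3] pathway and attack at the ynone carbonyl, and the mixed ketal could aromatise by loss of methanol or of silanol.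
Its second would be the carbinol detour: a stereocentre would be made without control, silylated, carried through four steps, unmasked and oxidised away, so that five steps would serve the oxidation level of one carbon.
Its third would be the Dess–Martin oxidation of A4: a hypervalent iodine oxidant would meet a free, electron-rich prenylresorcinol on the most precious material of the route.

The retrosynthesis first cuts the two aryl–carbonyl bonds, C1 of ring B–C(=O) and C1 of ring A–C(=O), and then the C3–CH2 bond that holds the prenyl group on ring B.
The enabling feature is that the two bridge carbons together form an oxalyl unit and each is flanked by an oxygen at C2 of its ring. Both rings can therefore serve as chelated ortho-alkoxy aryllithiums, and the bridge can enter as the bis(N-methoxy-N-methylamide) of oxalic acid, already at the dione oxidation level.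
No ring is built: ring B is bought as 4-bromoresorcinol and receives its prenyl group by lithiation at C3 between the two oxygens, and ring A is bought as 2-bromo-5-methoxyphenol. Ring B is joined to the bridge first and ring A last, in one flask.
There is thus no cycloaddition with regiochemistry left to chance, no sp3 carbinol carbon between the rings at any stage, and no oxidation once the rings are joined; the route has five steps.

Key step: step 4

Remark: LiTMP is taken from a titrated stock solution, and compounds 1, 3, 6 and 8 are assumed to be bought.

Step 1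
Reactants: 1 4-bromobenzene-1,3-diol (4-bromoresorcinol)
Product: 2 1-bromo-2,4-bis(methoxymethoxy)benzene
Conditions: NaH, DMF, 0 °C; MOMCl, 0 → 20 °C
Reagents that add atoms: chloromethyl methyl ether, COCCl
Why: Double O-alkylation of the phenoxides (MOM protection) gives two acetals that tolerate lithium amides and organolithiums and later act as the directing groups for metalation.

Step 2
Reactants: 2 1-bromo-2,4-bis(methoxymethoxy)benzene; 3 prenyl bromide (1-bromo-3-methylbut-2-ene)
Product: 5 1-bromo-2,4-bis(methoxymethoxy)-3-(3-methylbut-2-enyl)benzene, via aryllithium 4 (not isolated)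
Conditions: LiTMP, THF, −78 °C; then CuI (10 mol %), 3, −78 → 0 °C
Reagents that add atoms: none
Why: Directed ortho-metalation with a lithium amide, which does not exchange the bromine, should remove the proton at C3, the only one flanked by two coordinating acetal oxygens, and copper-catalysed allylic substitution at the primary carbon of 3 then fixes the prenyl group between the two oxygens.

Step 3
Reactants: 6 2-bromo-5-methoxyphenol
Product: 7 1-bromo-4-methoxy-2-(methoxymethoxy)benzene
Conditions: NaH, DMF, 0 °C; MOMCl, 0 → 20 °C
Reagents that add atoms: chloromethyl methyl ether, COCCl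
Why: O-Alkylation of the phenoxide (MOM protection) masks the acidic proton and provides the chelating ortho substituent for the aryllithium of step 4.

Step 4
Reactants: 5 1-bromo-2,4-bis(methoxymethoxy)-3-(3-methylbut-2-enyl)benzene; 8 N,N'-dimethoxy-N,N'-dimethyloxamide; 7 1-bromo-4-methoxy-2-(methoxymethoxy)benzene
Product: 13 1-[2,4-bis(methoxymethoxy)-3-(3-methylbut-2-enyl)phenyl]-2-[4-methoxy-2-(methoxymethoxy)phenyl]ethane-1,2-dione, via ring B aryllithium 9 (not isolated), via lithium hemiaminal 10 (not isolated), via ring A aryllithium 11 (not isolated), via dilithium bis-hemiaminal 12 (not isolated)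
Conditions: 5, n-BuLi, THF, −78 °C, cannulated slowly into 8 (1.15 equiv), THF, −78 °C; then 11 (1.5 equiv, from 7, n-BuLi, THF, −78 °C), −78 → −20 °C; poured into cold 0.5 M aq HCl
Reagents that add atoms: none
Why: Bromine–lithium exchange turns 5 into the chelated aryllithium 9, which adds once to the oxalic bis(amide) 8 to give the lithium chelate 10 that does not collapse at low temperature; the second aryllithium 11 then adds to the remaining amide carbonyl to give 12, and cold acid releases both carbonyl groups at once, so the dione appears directly at its final oxidation level. The closest known reaction type is the Weinreb ketone synthesis in its double form, the sequential one-flask addition of two different organolithium or Grignard reagents to an oxalic acid bis(amide) (N,N'-dimethoxy-N,N'-dimethyloxamide or 1,4-dimethylpiperazine-2,3-dione), which is an established route to unsymmetrical 1,2-diketones. No ring is closed and no lasting stereocentre is formed: the two hemiaminal carbons of 12 arise as a mixture and both revert to carbonyl carbons on hydrolysis. The step needs one aryl group per bridge carbon in crossed order and no attack on a free ketone; the persistence of the tetrahedral chelates secures the latter, because no ketone exists before the quench. Mono-addition of 9 should be secured by slow inverse addition to a small excess of 8 and by the lower reactivity of the amide in 10, which is shielded by the neighbouring tetrasubstituted alkoxide carbon and deactivated by its charge, and the slower second addition is driven by an excess of the cheaper 11. The more hindered ring B nucleophile is thus used on the unhindered diamide and the less hindered ring A nucleophile on the crowded mono-adduct, and any MOM group lost in the quench is harmless because all three are removed in step 5.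

Step 5
Reactants: 13 1-[2,4-bis(methoxymethoxy)-3-(3-methylbut-2-enyl)phenyl]-2-[4-methoxy-2-(methoxymethoxy)phenyl]ethane-1,2-dione
Product: 14 licoagrodione, 1-[2,4-dihydroxy-3-(3-methylbut-2-enyl)phenyl]-2-(2-hydroxy-4-methoxyphenyl)ethane-1,2-dione
Conditions: HCl (3 M in MeOH), THF, 20 °C
Reagents that add atoms: none
Why: Acid-catalysed transacetalisation of the three MOM ethers to methanol (MOM removal) should proceed at ambient temperature, the two acetals ortho to a carbonyl group leaving first with carbonyl assistance, while the trisubstituted alkene should not be protonated under these conditions and the freed 2-hydroxy groups are held in hydrogen bonds to the carbonyl oxygens.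

**Compound list**

1 | 4-bromobenzene-1,3-diol (4-bromoresorcinol) | Oc1ccc(Br)c(O)c1 | starting material
2 | 1-bromo-2,4-bis(methoxymethoxy)benzene | COCOc1ccc(Br)c(OCOC)c1 | intermediate
3 | prenyl bromide (1-bromo-3-methylbut-2-ene) | CC(C)=CCBr | starting material
4 | [3-bromo-2,6-bis(methoxymethoxy)phenyl]lithium | COCOc1ccc(Br)c(OCOC)c1[Li] | intermediate
5 | 1-bromo-2,4-bis(methoxymethoxy)-3-(3-methylbut-2-enyl)benzene | COCOc1ccc(Br)c(OCOC)c1CC=C(C)C | intermediate
6 | 2-bromo-5-methoxyphenol | COc1ccc(Br)c(O)c1 | starting material
7 | 1-bromo-4-methoxy-2-(methoxymethoxy)benzene | COCOc1cc(OC)ccc1Br | intermediate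
8 | N,N'-dimethoxy-N,N'-dimethyloxamide | CON(C)C(=O)C(=O)N(C)OC | starting material
9 | [2,4-bis(methoxymethoxy)-3-(3-methylbut-2-enyl)phenyl]lithium | [Li]c1ccc(OCOC)c(CC=C(C)C)c1OCOC | intermediate
10 | lithium 1-[2,4-bis(methoxymethoxy)-3-(3-methylbut-2-enyl)phenyl]-1,2-bis[methoxy(methyl)amino]-2-oxoethan-1-olate (racemic) | CON(C)C(=O)C(O[Li])(N(C)OC)c1ccc(OCOC)c(CC=C(C)C)c1OCOC | intermediate
11 | [4-methoxy-2-(methoxymethoxy)phenyl]lithium | COCOc1cc(OC)ccc1[Li] | intermediate
12 | dilithium 1-[2,4-bis(methoxymethoxy)-3-(3-methylbut-2-enyl)phenyl]-1,2-bis[methoxy(methyl)amino]-2-[4-methoxy-2-(methoxymethoxy)phenyl]ethane-1,2-diolate (diastereomer mixture) | CON(C)C(O[Li])(c1ccc(OC)cc1OCOC)C(O[Li])(N(C)OC)c1ccc(OCOC)c(CC=C(C)C)c1OCOC | intermediate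
13 | 1-[2,4-bis(methoxymethoxy)-3-(3-methylbut-2-enyl)phenyl]-2-[4-methoxy-2-(methoxymethoxy)phenyl]ethane-1,2-dione | COCOc1cc(OC)ccc1C(=O)C(=O)c1ccc(OCOC)c(CC=C(C)C)c1OCOC | intermediate
14 | licoagrodione, 1-[2,4-dihydroxy-3-(3-methylbut-2-enyl)phenyl]-2-(2-hydroxy-4-methoxyphenyl)ethane-1,2-dione | COc1ccc(C(=O)C(=O)c2ccc(O)c(CC=C(C)C)c2O)c(O)c1 | target

Total step count: 5. Longest linear sequence: 4 steps (steps 1, 2, 4 and 5); step 3 is a one-step branch.

Steps most likely to fail:

Step 4 (key step). The second aryllithium may add too slowly to the crowded, anionic mono-adduct. A hemiaminal may also collapse before the quench, so that a free ketone is attacked, or the basic aryllithium may strip the methoxy group from an amide nitrogen. The fallback sets out from 5 and 7 and builds the bridge one carbon at a time. Aryllithium 9 (from 5 and n-BuLi) would be acylated with N-methoxy-N-methylacetamide to the methyl ketone 1-[2,4-bis(methoxymethoxy)-3-(3-methylbut-2-enyl)phenyl]ethan-1-one F1. A palladium-catalysed ketone α-arylation of F1 with 7 (Pd(OAc)2, XPhos, NaOt-Bu, toluene, 80 °C) would give the deoxybenzoin 1-[2,4-bis(methoxymethoxy)-3-(3-methylbut-2-enyl)phenyl]-2-[4-methoxy-2-(methoxymethoxy)phenyl]ethan-1-one F2. Base-mediated aerobic oxidation of its doubly activated methylene group (DABCO, air, DMF, 90 °C) would come back to the route at 13, with all three phenols still protected.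

Step 2. Alkylation of the crowded aryllithium 4 may be slow, may go partly at the tertiary end of the allyl system, or may be overtaken by halogen–metal exchange with the allylic bromide. The fallback sets out from 2: the anion 4 would be quenched with iodine to 1-bromo-3-iodo-2,4-bis(methoxymethoxy)benzene F3. The prenyl group would then be introduced by a Stille coupling at the more reactive carbon–iodine bond with tributyl(3-methylbut-2-enyl)stannane (Pd(PPh3)4, DMF, 80 °C), which comes back to the route at 5.

Step 5. Acid may induce cyclisation of the prenyl chain onto a freed neighbouring phenol, or hydration of the alkene, before the slowest acetal at the 4-oxygen of ring B is cleaved. The fallback sets out from 2 and makes the trisubstituted alkene only after the acid step. Metalation as in step 2 and alkylation with allyl bromide would give 1-bromo-2,4-bis(methoxymethoxy)-3-(prop-2-enyl)benzene F4. The sequence of step 4 (n-BuLi; 8; 11) would give 1-[2,4-bis(methoxymethoxy)-3-(prop-2-enyl)phenyl]-2-[4-methoxy-2-(methoxymethoxy)phenyl]ethane-1,2-dione F5. Methanolic HCl would give 1-[2,4-dihydroxy-3-(prop-2-enyl)phenyl]-2-(2-hydroxy-4-methoxyphenyl)ethane-1,2-dione F6, whose monosubstituted alkene is not protonated. Cross-metathesis with 2-methylbut-2-ene (second-generation Grubbs catalyst (H2IMes)(PCy3)Cl2Ru=CHPh, CH2Cl2, 40 °C) would come back to the route at 14.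

**Further compounds**

F1 | step 4 | 1-[2,4-bis(methoxymethoxy)-3-(3-methylbut-2-enyl)phenyl]ethan-1-one | CC(=O)c1ccc(OCOC)c(CC=C(C)C)c1OCOC
F2 | step 4 | 1-[2,4-bis(methoxymethoxy)-3-(3-methylbut-2-enyl)phenyl]-2-[4-methoxy-2-(methoxymethoxy)phenyl]ethan-1-one | COCOc1cc(OC)ccc1CC(=O)c1ccc(OCOC)c(CC=C(C)C)c1OCOC
F3 | step 2 | 1-bromo-3-iodo-2,4-bis(methoxymethoxy)benzene | COCOc1ccc(Br)c(OCOC)c1I
F4 | step 5 | 1-bromo-2,4-bis(methoxymethoxy)-3-(prop-2-enyl)benzene | COCOc1ccc(Br)c(OCOC)c1CC=C
F5 | step 5 | 1-[2,4-bis(methoxymethoxy)-3-(prop-2-enyl)phenyl]-2-[4-methoxy-2-(methoxymethoxy)phenyl]ethane-1,2-dione | COCOc1cc(OC)ccc1C(=O)C(=O)c1ccc(OCOC)c(CC=C)c1OCOC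
F6 | step 5 | 1-[2,4-dihydroxy-3-(prop-2-enyl)phenyl]-2-(2-hydroxy-4-methoxyphenyl)ethane-1,2-dione | COc1ccc(C(=O)C(=O)c2ccc(O)c(CC=C)c2O)c(O)c1
A1 | direct plan | 1-methoxy-2-(3-methylbut-2-enyl)-1,3-bis(trimethylsilyloxy)buta-1,3-diene | C=C(O[Si](C)(C)C)C(CC=C(C)C)=C(OC)O[Si](C)(C)C
A2 | direct plan | 1-(tert-butyldimethylsilyloxy)-1-[4-methoxy-2-(methoxymethoxy)phenyl]but-3-yn-2-one (racemic) | C#CC(=O)C(O[Si](C)(C)C(C)(C)C)c1ccc(OC)cc1OCOC
A3 | direct plan | 2-(tert-butyldimethylsilyloxy)-1-[2,4-dihydroxy-3-(3-methylbut-2-enyl)phenyl]-2-[4-methoxy-2-(methoxymethoxy)phenyl]ethan-1-one (racemic) | COCOc1cc(OC)ccc1C(O[Si](C)(C)C(C)(C)C)C(=O)c1ccc(O)c(CC=C(C)C)c1O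
A4 | direct plan | 1-[2,4-dihydroxy-3-(3-methylbut-2-enyl)phenyl]-2-hydroxy-2-[4-methoxy-2-(methoxymethoxy)phenyl]ethan-1-one (racemic) | COCOc1cc(OC)ccc1C(O)C(=O)c1ccc(O)c(CC=C(C)C)c1O
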